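## Structural features

The target 19 consists of two 2-(4-methoxyphenyl)chroman-4-one (flavanone) units joined by a single C–C bond between C3 and C3''. Ring A of the unprimed unit carries free phenols at C5 and C7, whereas ring A of the doubly primed unit carries a chelated phenol at C5'' and a methyl ether at C7'', so the molecule is only pseudo-C2-symmetric. C2, C3, C3'' and C2'' are four contiguous stereocentres, all R, and in both rings C the anisyl group and the inter-unit bond are cis (H2/H3 and H2''/H3'' on the same face), the less stable arrangement of a 2,3-disubstituted chromanone. C3–H and C3''–H are α to aryl ketones and β to the ring oxygens, so base epimerises them to trans and opens ring C by retro-oxa-Michael reaction; O1–C2 and O1''–C2'' are 4-methoxybenzylic ethers that acid can ionise and hydrogen on Pd/C can cleave. The real difficulty is the crowded C3–C3'' bond flanked by two kinetically defined cis pairs, together with the need to tell two nearly identical halves apart at O7. The plan exploits the fact that O1, C2 and ring B of the unprimed unit together form a 4-methoxybenzyl ether of the C8a oxygen: its benzylic C–H is the sixth atom counted from C3, so a carbenoid at C3 can close ring C by forming C2–C3 and set both centres in one event. The doubly primed half passes through that event as a flat flavone (C2''=C3''), free of stereocentres and of acidic hydrogens, and is saturated at the end by cis addition of hydrogen.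

## Logic of the disconnections

19 to 18. The O–CH2 bonds at O5 (4-methoxybenzyl), O7 and O5'' (both benzyl) are cut. The three phenols must be masked during carbenoid and enolate chemistry, and hydrogenolysis removes all three masks without base or acid. The skeleton is unchanged, but O–H bonds that would intercept a carbenoid are gone. The forward step must spare O1–C2, O1''–C2'' and both ketones.

18 to 17. The C2''–H and C3''–H bonds are removed, which returns the C2''=C3'' alkene. A cis pair results from delivery of two hydrogens to one face, and the alkene form is inert in all earlier steps. Two stereocentres disappear, and 17 holds only C2 and C3. The forward step has to hydrogenate a hindered tetrasubstituted alkene with face control and without base.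

17 to 16. The C2–C3 bond is cut and ring C of the unprimed unit is opened; C2 becomes the CH2 of a 4-methoxybenzyl ether and C3 a diazo carbon. This is the one bond of ring C whose formation can set C2 and C3 cis under kinetic control without an enolate. One ring and two stereocentres are removed, and 16 is achiral with two equivalent ortho ethers. The forward step must favour insertion over ylide formation, rearrangement and arene attack, and the catalyst must supply both the cis and the absolute sense.

16 to 15. The C3=N2 bond is cut to leave a methylene. That methylene lies between an aryl ketone and C3'' of the flavone and is acidic enough for direct diazo transfer. The sensitive diazo group is thus introduced immediately before use. The forward step needs only an amine base and cold, dark handling.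

15 to 6 and 14. The C3–C3'' bond is cut between the methyl carbon of a ketone and an iodinated flavone carbon. It is the central bond, it divides the molecule into halves of similar size, and at this stage it carries no stereocentre. The 5,7-dioxygenated half becomes 6 and the 7''-methoxy half becomes 14, so the two halves differ from the start. The forward step must couple a methyl ketone enolate once with a hindered α-iodo enone under a base that the flavone tolerates.

14 to 12 (via 13). The C3''–I bond is cut. C3''–H is the most acidic ring hydrogen, so iodine can be placed through the anion and not by electrophilic substitution, which would compete at C6'' and C8''. One functional group is removed. The forward step needs low-temperature metalation that leaves the benzyl ether alone.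

12 to 11. The O1''–C2'' bond is cut, opening the pyranone to a phenol and a 1,3-diketone. Cyclodehydration of such diketones is the standard closure of a flavone. One ring is removed. The forward acid must be mild enough for the benzyl ether next to the carbonyl.

11 to 8 and 9 (via 10). The C2''–C3'' bond is cut between the acetyl methyl carbon and an aroyl carbon. Acyl transfer from the phenol oxygen to carbon makes this bond intramolecularly and regiospecifically. The half is reduced to an acetophenone and an acid chloride. The forward step needs the free ortho phenol of 8.

8 to 7 and 2. The O5''–CH2 bond of the benzyl ether is cut. Benzyl, not 4-methoxybenzyl, is chosen here so that this ether is a poorer hydride donor than the reacting ethers in the insertion. The half is traced to commercial 7, which already carries the 7''-methoxy group. The forward step must stop at the mono-ether, which the chelation of the second hydroxyl secures.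

6 to 5 and 4. The O–CH2 bond of one ortho 4-methoxybenzyl ether is cut, leaving a chelated phenol. With both ortho oxygens carrying the same activated group, the later insertion has two equivalent C–H donors and no regiochemical choice. The gain is a ketone with a single free hydroxyl. The forward step must alkylate a strongly hydrogen-bonded phenol, which calls for a polar solvent and heat but no longer risks attack at ring carbon, because only one phenoxide remains.

5 to 3 and 4. The O–CH2 bond of the other ortho 4-methoxybenzyl ether is cut. Of the two ortho hydroxyls of 3 only one can be chelated at a time, so the first ortho ether forms under mild conditions. This leads back to a simple mono-ether of the triphenol. The forward step must stop after one alkylation, which the chelation of the remaining hydroxyl secures.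

3 to 1 and 2. The O7–CH2 bond of the benzyl ether is cut. The para hydroxyl is the most acidic and is not hydrogen-bonded, so it can be etherified first. A plain benzyl group is placed there because this oxygen is a spectator that only has to leave in the final hydrogenolysis. One step from a commercial triphenol. The forward step must favour O- over C-alkylation and must not overrun to a diether, which is why the three ethers are introduced one at a time under graded conditions.

## Other disconnections considered

Alternative 1: The cut removes both rings A (O1–C8a, C4–C4a and their doubly primed counterparts) and then joins C2 to C2'', which leads back to the all-trans cyclobutane diacid A1. In the forward direction, one-electron oxidation of an anisyl ring of A1 by an excited acridinium photocatalyst would break the strained bond between the two anisyl carbons. Each carboxyl group would then capture the benzylic carbon three atoms away, and a second oxidation would complete the exo,exo dilactone A2. A2 holds C2, C3, C3'', C2'', both O1 atoms and both C4 carbons in the relative configuration of the target.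
- In its favour: four stereocentres arise from one symmetric event, no diazo compound is needed, and A1 could in principle be made enantioenriched by an asymmetric photocycloaddition. On stereocentres created per step it is better than the chosen plan, which sets two.
- Against it: the radical cation of a 1,2-diarylcyclobutane may fall apart into two alkene fragments before the carboxyl groups close. A2 still lacks both rings A, whose attachment is the harder half of the problem. A symmetric intermediate cannot distinguish O7 from O7''.
- Comparison: both key steps rely on a benzylic position activated by a 4-methoxyphenyl ring, but the chosen insertion has the closer reaction class behind it. The chosen plan builds the difference between the halves into its fragments. Step counts to the target are comparable once ring A attachment and desymmetrisation are added.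

Alternative 2: The cut is O1–C2 and C3–C4 in each unit, which gives the (Z,Z)-diene A3 and the two salicylaldehydes A4 and A5. In the forward direction, each aldehyde would be converted by an orthoformate and a chiral phosphoric acid into an ortho-quinone methide oxocarbenium ion that adds across one Z alkene of A3, giving the biflavan A6.
- In its favour: it is the most convergent of the plans (three components, four bonds, two rings). The cis C2/C3 relationship would follow from the Z geometry. Two different aldehydes distinguish O7 from O7'', which makes it the equal of the chosen plan on that point and better on convergence.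
- Against it: a cationic cycloaddition may become stepwise, which would lose the Z geometry. A conjugated diene offers 1,2- and 1,4-modes of addition. The electron-rich A3 may isomerise under acid. Using two aldehydes in turn requires the reaction to stop cleanly after the first addition. A6 has C4 and C4'' as benzylic methyl ethers, so two oxidations to ketones must follow beside the epimerisable C3 and C3''.
- Comparison: the skeleton is reached in fewer steps (better), but the oxidation level is wrong, whereas the chosen insertion delivers the C4 ketone directly and sets only the centres that are kept.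

Alternative 3: The cut is O1–C8a and C4–C4a in each unit. Aminolysis of A2 would give the bis(N-methoxy-N-methylamide) diol A7. In the forward direction, its two potassium alkoxides would add to the aryne released from silyl triflate A8 by a fluoride source, and each aryl anion would attack the neighbouring amide carbonyl to give the tetrabenzyl biflavanone A9.
- In its favour: all four stereocentres are taken over from A2, so none is created on the sensitive flavanone. The regiochemistry of a 3-alkoxy aryne places O1 and C4 correctly. It is the shortest plan on paper, and on step economy and on early setting of configuration it is better than the chosen plan.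
- Against it: A9 is symmetric and has a benzyl ether where the 7''-methyl ether is needed, so 19 could only be reached by a statistical mono-methylation or by two different arynes added one after the other. Each alkoxide of A7 can instead relactonise to A2 or undergo retro-aldol cleavage. The basic fluoride medium endangers the cis centres of A9 once formed.
- Comparison: the chosen plan is longer but keeps every step after the creation of stereocentres free of base and carries the O7/O7'' difference from the first step.

Key step: step 10

Assumption: Rh2(S-PTTL)4 in step 10 and the ligand antipode in step 11 are taken to induce the 2R,3R and 2''R,3''R sense; if either induces the opposite sense, the mirror-image catalyst (from D-tert-leucine) or ligand is used with no other change.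

## Route

Step 1
Reactants: 1 2',4',6'-trihydroxyacetophenone; 2 benzyl bromide
Product: 3 1-[4-(benzyloxy)-2,6-dihydroxyphenyl]ethanone
Conditions: K2CO3 (1.0 equiv), 2 (1.0 equiv, slow addition), DMF, 0 °C → rt
Reagents that add atoms: none
Why: Williamson etherification; the para hydroxyl is the most acidic and is not hydrogen-bonded to the acetyl group, so one equivalent of base forms its phenoxide first and one equivalent of halide should give the 4-O-benzyl ether, while the low temperature and the absence of excess base hold back C-benzylation and a second alkylation.

Step 2
Reactants: 3 1-[4-(benzyloxy)-2,6-dihydroxyphenyl]ethanone; 4 4-methoxybenzyl chloride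
Product: 5 1-[4-(benzyloxy)-2-hydroxy-6-(4-methoxybenzyloxy)phenyl]ethanone
Conditions: K2CO3 (1.2 equiv), 4 (1.05 equiv), Bu4NI (cat.), acetone, reflux
Reagents that add atoms: none
Why: Williamson monoalkylation; only one of the two ortho hydroxyls can be chelated to the carbonyl at a time, so the other reacts readily, and after the first etherification the remaining hydroxyl is locked in a hydrogen bond and reacts much more slowly, which should stop the reaction at the mono-ether.

Step 3
Reactants: 5 1-[4-(benzyloxy)-2-hydroxy-6-(4-methoxybenzyloxy)phenyl]ethanone; 4 4-methoxybenzyl chloride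
Product: 6 1-[4-(benzyloxy)-2,6-bis(4-methoxybenzyloxy)phenyl]ethanone
Conditions: K2CO3 (2 equiv), 4 (1.2 equiv), Bu4NI (cat.), DMF, 60 °C
Reagents that add atoms: none
Why: Williamson etherification of the chelated phenol, which needs a polar aprotic solvent, heat and iodide catalysis; with two of the three oxygens already capped the ring is no longer a phloroglucinol polyanion, so O-alkylation should dominate over attack at ring carbon.

Step 4
Reactants: 7 2',6'-dihydroxy-4'-methoxyacetophenone; 2 benzyl bromide
Product: 8 1-[2-(benzyloxy)-6-hydroxy-4-methoxyphenyl]ethanone
Conditions: K2CO3 (1.1 equiv), acetone, reflux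
Reagents that add atoms: none
Why: Williamson monoalkylation; after the first benzylation the remaining hydroxyl is locked in a hydrogen bond to the acetyl group and reacts much more slowly, which should stop the reaction at the mono-ether.

Step 5
Reactants: 8 1-[2-(benzyloxy)-6-hydroxy-4-methoxyphenyl]ethanone; 9 4-methoxybenzoyl chloride
Product: 11 1-[2-(benzyloxy)-6-hydroxy-4-methoxyphenyl]-3-(4-methoxyphenyl)propane-1,3-dione, via aryl 4-methoxybenzoate 10 (not isolated)
Conditions: pyridine, 0 °C → rt; then KOH (powder, 3 equiv), 50 °C; AcOH quench
Reagents that add atoms: none
Why: O-acylation of the phenol followed by Baker–Venkataraman rearrangement: the acetyl enolate attacks the neighbouring ester carbonyl (intramolecular Claisen-type acyl transfer from O to C) and the product rests as its stabilised diketone enolate until the quench.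

Step 6
Reactants: 11 1-[2-(benzyloxy)-6-hydroxy-4-methoxyphenyl]-3-(4-methoxyphenyl)propane-1,3-dione
Product: 12 5-(benzyloxy)-7-methoxy-2-(4-methoxyphenyl)-4H-chromen-4-one
Conditions: TsOH·H2O (cat.), toluene, 80 °C
Reagents that add atoms: none
Why: Acid-catalysed cyclodehydration: the phenol adds to the anisoyl carbonyl and loss of water gives the 4-pyranone ring; a catalytic sulfonic acid in toluene is mild enough for the benzyl ether next to the carbonyl.

Step 7
Reactants: 12 5-(benzyloxy)-7-methoxy-2-(4-methoxyphenyl)-4H-chromen-4-one
Product: 14 5-(benzyloxy)-3-iodo-7-methoxy-2-(4-methoxyphenyl)-4H-chromen-4-one, via 3-lithioflavone 13 (not isolated)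
Conditions: LiN(iPr)2 (1.3 equiv), THF, −78 °C; then I2, −78 → 0 °C
Reagents that add atoms: iodine, II
Why: Directed deprotonation of the vinylic C3–H (flanked by the carbonyl and the ring oxygen) and iodinolysis of the organolithium; placing iodine through the anion avoids electrophilic iodination at C6 or C8 of the dialkoxy ring A.

Step 8
Reactants: 6 1-[4-(benzyloxy)-2,6-bis(4-methoxybenzyloxy)phenyl]ethanone; 14 5-(benzyloxy)-3-iodo-7-methoxy-2-(4-methoxyphenyl)-4H-chromen-4-one
Product: 15 5-(benzyloxy)-3-{2-[4-(benzyloxy)-2,6-bis(4-methoxybenzyloxy)phenyl]-2-oxoethyl}-7-methoxy-2-(4-methoxyphenyl)-4H-chromen-4-one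
Conditions: Pd2(dba)3 (2.5 mol %), Xantphos (6 mol %), K3PO4 (3 equiv), toluene, 90 °C
Reagents that add atoms: none
Why: Palladium-catalysed α-arylation (here alkenylation) of a methyl ketone: oxidative addition of zerovalent palladium to the C3–I bond, exchange with the potassium enolate of 6 and reductive elimination, helped by the wide bite angle of the ligand. Ketone 6 has one enolisable position and the more acidic product rests as its enolate, which should prevent a second coupling; the weak phosphate base spares the flavone.

Step 9
Reactants: 15 5-(benzyloxy)-3-{2-[4-(benzyloxy)-2,6-bis(4-methoxybenzyloxy)phenyl]-2-oxoethyl}-7-methoxy-2-(4-methoxyphenyl)-4H-chromen-4-one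
Product: 16 5-(benzyloxy)-3-{2-[4-(benzyloxy)-2,6-bis(4-methoxybenzyloxy)phenyl]-1-diazo-2-oxoethyl}-7-methoxy-2-(4-methoxyphenyl)-4H-chromen-4-one
Conditions: 4-AcNHC6H4SO2N3 (1.3 equiv), DBU (1.5 equiv), MeCN, 0 °C → rt, dark
Reagents that add atoms: 4-acetamidobenzenesulfonyl azide, CC(=O)Nc1ccc(cc1)S(=O)(=O)N=[N+]=[N-]
Why: Regitz diazo transfer: the methylene between the aryl ketone and C3 of the flavone is acidic enough for an amidine base, its enolate attacks the terminal nitrogen of the sulfonyl azide and loss of the sulfonamide leaves the diazo group. No stereocentre is present yet, so the base does no harm; the product is kept cold and dark and used at once, because alkenyl diazo compounds can close to pyrazoles on standing.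

Step 10
Reactants: 16 5-(benzyloxy)-3-{2-[4-(benzyloxy)-2,6-bis(4-methoxybenzyloxy)phenyl]-1-diazo-2-oxoethyl}-7-methoxy-2-(4-methoxyphenyl)-4H-chromen-4-one
Product: 17 (2R,3R)-7-(benzyloxy)-3-[5-(benzyloxy)-7-methoxy-2-(4-methoxyphenyl)-4-oxo-4H-chromen-3-yl]-5-(4-methoxybenzyloxy)-2-(4-methoxyphenyl)chroman-4-one (2,3-cis)
Conditions: Rh2(S-PTTL)4 (dirhodium tetrakis[N-phthaloyl-(S)-tert-leucinate], 2 mol %), toluene, 4 Å MS, −40 → 0 °C, slow addition of 16
Reagents that add atoms: none
Why: Rh2(S-PTTL)4 expels N2 from 16 to give a rhodium carbenoid at C3 with the aroyl group as acceptor and the flavon-3-yl group as donor, and this electrophilic carbon takes up a benzylic C–H bond of an ortho 4-methoxybenzyl ether through a concerted, asynchronous three-centre transition state with hydride-transfer character, forming C2–C3 and releasing the catalyst. The closest known reaction type is the dirhodium-carboxylate-catalysed intramolecular C–H insertion of ortho-alkoxyaryl α-diazo ketones and of aryldiazoacetates into ether C–H bonds, which gives cis-2,3-disubstituted chroman-4-ones and dihydrobenzofurans. Ring C closes as a six-membered ring by 1,6-insertion (carbenoid carbon, C4, C4a, C8a, O1, C2) through a chair-like array. C2 is fixed by which of the two enantiotopic benzylic hydrogens the carbenoid engages, a choice made by the wall of N-phthaloyl-tert-leucinate ligands around the rhodium. C3 is created in the same event and should come out cis to C2, because the anisyl group sits pseudo-equatorial while the flavonyl group on the carbenoid turns away from the ligand wall, so that both hydrogens end on one face. The step needs insertion to win over oxonium ylide formation with [1,2]-shift, Wolff rearrangement, attack on the C2'' anisyl ring and insertion into the 5''-benzyl ether. The substrate supports this with a C–H bond activated by both oxygen and the 4-methoxyphenyl ring, two equivalent ortho ethers that lead to the same product, a 7-benzyl ether para to the carbonyl and out of reach, a less activated plain benzyl group at O5'' that could only close a seven-membered ring, and no β-hydrogen on the carbenoid; a rhodium carboxylate at low temperature, unlike a copper catalyst such as Cu(acac)2, favours insertion over ylide chemistry.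

Step 11
Reactants: 17 (2R,3R)-7-(benzyloxy)-3-[5-(benzyloxy)-7-methoxy-2-(4-methoxyphenyl)-4-oxo-4H-chromen-3-yl]-5-(4-methoxybenzyloxy)-2-(4-methoxyphenyl)chroman-4-one
Product: 18 (2R,3R)-7-(benzyloxy)-3-[(2R,3R)-5-(benzyloxy)-7-methoxy-2-(4-methoxyphenyl)-4-oxochroman-3-yl]-5-(4-methoxybenzyloxy)-2-(4-methoxyphenyl)chroman-4-one (cis,cis)
Conditions: [Rh(cod)Cl]2 (2.5 mol %), chiral ferrocenyl bisphosphine–thiourea ligand (5.5 mol %), H2 (60 atm), CH2Cl2/i-PrOH, 40 °C
Reagents that add atoms: none
Why: Proposed new method: a monovalent rhodium–bisphosphine hydride complex, held to the substrate by the alkene and by a hydrogen bond from the thiourea arm of the ligand to the C4'' carbonyl, should deliver both hydrogens to one face of C2''=C3'' (migratory insertion, then reductive elimination with retention), so that C2'' and C3'' come out cis and the ligand antipode selects the 2''R,3''R face; the closest known reaction type is the rhodium/chiral bisphosphine hydrogenation of 2-substituted chromones to chromanones and of tetrasubstituted α,β-unsaturated carbonyl compounds with bisphosphine–thiourea ligands, whereas a tetrasubstituted 2-aryl-3-alkyl flavone has not been used; the medium is neutral, so C3 should not epimerise, and rhodium leaves benzyl ethers and aryl ketones untouched.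

Step 12
Reactants: 18 (2R,3R)-7-(benzyloxy)-3-[(2R,3R)-5-(benzyloxy)-7-methoxy-2-(4-methoxyphenyl)-4-oxochroman-3-yl]-5-(4-methoxybenzyloxy)-2-(4-methoxyphenyl)chroman-4-one
Product: 19 (2R,3R)-5,7-dihydroxy-3-[(2R,3R)-5-hydroxy-7-methoxy-2-(4-methoxyphenyl)-4-oxochroman-3-yl]-2-(4-methoxyphenyl)chroman-4-one (CNP0184936.2)
Conditions: H2 (1 atm), 10% Pd/C, EtOAc/THF, rt
Reagents that add atoms: none
Why: Hydrogenolysis of one aryl 4-methoxybenzyl ether and two aryl benzyl ethers over Pd/C; the neutral medium should leave the four cis-related centres untouched, and the ring O1–C2 and O1''–C2'' bonds, being secondary, hindered and part of a ring, should react more slowly than the primary benzylic C–O bonds if the reaction is stopped after three equivalents of hydrogen.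

## Compound list

1 | 2',4',6'-trihydroxyacetophenone | CC(=O)c1c(O)cc(O)cc1O | starting material
2 | benzyl bromide | BrCc1ccccc1 | starting material
3 | 1-[4-(benzyloxy)-2,6-dihydroxyphenyl]ethanone | CC(=O)c1c(O)cc(OCc2ccccc2)cc1O | intermediate
4 | 4-methoxybenzyl chloride | COc1ccc(CCl)cc1 | starting material
5 | 1-[4-(benzyloxy)-2-hydroxy-6-(4-methoxybenzyloxy)phenyl]ethanone | CC(=O)c1c(O)cc(OCc2ccccc2)cc1OCc1ccc(OC)cc1 | intermediate
6 | 1-[4-(benzyloxy)-2,6-bis(4-methoxybenzyloxy)phenyl]ethanone | CC(=O)c1c(OCc2ccc(OC)cc2)cc(OCc2ccccc2)cc1OCc1ccc(OC)cc1 | intermediate
7 | 2',6'-dihydroxy-4'-methoxyacetophenone | CC(=O)c1c(O)cc(OC)cc1O | starting material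
8 | 1-[2-(benzyloxy)-6-hydroxy-4-methoxyphenyl]ethanone | CC(=O)c1c(O)cc(OC)cc1OCc1ccccc1 | intermediate
9 | 4-methoxybenzoyl chloride | COc1ccc(cc1)C(=O)Cl | starting material
10 | 2-acetyl-3-(benzyloxy)-5-methoxyphenyl 4-methoxybenzoate (not isolated) | CC(=O)c1c(OC(=O)c2ccc(OC)cc2)cc(OC)cc1OCc1ccccc1 | intermediate
11 | 1-[2-(benzyloxy)-6-hydroxy-4-methoxyphenyl]-3-(4-methoxyphenyl)propane-1,3-dione | COc1ccc(cc1)C(=O)CC(=O)c1c(O)cc(OC)cc1OCc1ccccc1 | intermediate
12 | 5-(benzyloxy)-7-methoxy-2-(4-methoxyphenyl)-4H-chromen-4-one | COc1ccc(cc1)C1=CC(=O)c2c(OCc3ccccc3)cc(OC)cc2O1 | intermediate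
13 | 5-(benzyloxy)-3-lithio-7-methoxy-2-(4-methoxyphenyl)-4H-chromen-4-one (not isolated) | COc1ccc(cc1)C1=C([Li])C(=O)c2c(OCc3ccccc3)cc(OC)cc2O1 | intermediate
14 | 5-(benzyloxy)-3-iodo-7-methoxy-2-(4-methoxyphenyl)-4H-chromen-4-one | COc1ccc(cc1)C1=C(I)C(=O)c2c(OCc3ccccc3)cc(OC)cc2O1 | intermediate
15 | 5-(benzyloxy)-3-{2-[4-(benzyloxy)-2,6-bis(4-methoxybenzyloxy)phenyl]-2-oxoethyl}-7-methoxy-2-(4-methoxyphenyl)-4H-chromen-4-one | COc1ccc(COc2cc(OCc3ccccc3)cc(OCc3ccc(OC)cc3)c2C(=O)CC2=C(c3ccc(OC)cc3)Oc3cc(OC)cc(OCc4ccccc4)c3C2=O)cc1 | intermediate
16 | 5-(benzyloxy)-3-{2-[4-(benzyloxy)-2,6-bis(4-methoxybenzyloxy)phenyl]-1-diazo-2-oxoethyl}-7-methoxy-2-(4-methoxyphenyl)-4H-chromen-4-one | COc1ccc(COc2cc(OCc3ccccc3)cc(OCc3ccc(OC)cc3)c2C(=O)C(=[N+]=[N-])C2=C(c3ccc(OC)cc3)Oc3cc(OC)cc(OCc4ccccc4)c3C2=O)cc1 | intermediate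
17 | (2R,3R)-7-(benzyloxy)-3-[5-(benzyloxy)-7-methoxy-2-(4-methoxyphenyl)-4-oxo-4H-chromen-3-yl]-5-(4-methoxybenzyloxy)-2-(4-methoxyphenyl)chroman-4-one | COc1ccc([C@@H]2Oc3cc(OCc4ccccc4)cc(OCc4ccc(OC)cc4)c3C(=O)[C@@H]2C2=C(c3ccc(OC)cc3)Oc3cc(OC)cc(OCc4ccccc4)c3C2=O)cc1 | intermediate
18 | (2R,3R)-7-(benzyloxy)-3-[(2R,3R)-5-(benzyloxy)-7-methoxy-2-(4-methoxyphenyl)-4-oxochroman-3-yl]-5-(4-methoxybenzyloxy)-2-(4-methoxyphenyl)chroman-4-one | COc1ccc([C@@H]2Oc3cc(OCc4ccccc4)cc(OCc4ccc(OC)cc4)c3C(=O)[C@@H]2[C@H]2C(=O)c3c(OCc4ccccc4)cc(OC)cc3O[C@H]2c2ccc(OC)cc2)cc1 | intermediate
19 | (2R,3R)-5,7-dihydroxy-3-[(2R,3R)-5-hydroxy-7-methoxy-2-(4-methoxyphenyl)-4-oxochroman-3-yl]-2-(4-methoxyphenyl)chroman-4-one | COc1ccc([C@@H]2Oc3cc(O)cc(O)c3C(=O)[C@@H]2[C@H]2C(=O)c3c(O)cc(OC)cc3O[C@H]2c2ccc(OC)cc2)cc1 | target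

## Step count and least certain steps

Total: 12 steps. Longest linear sequence: 9 steps (7 → 8 → 11 → 12 → 14 → 15 → 16 → 17 → 18 → 19); the branch 1 → 3 → 5 → 6 (steps 1 to 3) joins this line at step 8.

Step 11 (Proposed new method). Most likely failure: no turnover, because the crowded tetrasubstituted alkene does not bind rhodium, or poor facial selectivity, because the resident C3 centre opposes the ligand. Fallback with known chemistry: setting out from 17, hydrogenation over Pd(OH)2/C under H2 (3–4 atm) in EtOAc/THF at room temperature saturates the flavone alkene by delivery of both hydrogens from the catalyst surface to one face, which again gives a cis pair. The same conditions cleave the benzyl and 4-methoxybenzyl ethers, so the route is rejoined at 19 without passing through 18. The face is then chosen by the substrate alone; the two possible cis products are diastereomers and would be separated by chromatography. Migration of the double bond toward C3 on the metal surface is the risk to watch. No new compound arises.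

Step 10 (key step). Most likely failure: capture of the carbenoid by the ortho ether oxygen (a five-membered oxonium ylide) followed by [1,2]-shift of the 4-methoxybenzyl group, or loss of enantio- and cis-selectivity, because a keto carbenoid is less discriminating than an ester carbenoid. Fallback: setting out from 15, MgBr2·OEt2 in CH2Cl2 removes one chelating ortho 4-methoxybenzyl group to give 5-(benzyloxy)-3-{2-[4-(benzyloxy)-2-hydroxy-6-(4-methoxybenzyloxy)phenyl]-2-oxoethyl}-7-methoxy-2-(4-methoxyphenyl)-4H-chromen-4-one F1. Heating F1 with N,N-dimethylformamide dimethyl acetal formylates the active methylene and closes the 2-unsubstituted chromone 3-[7-(benzyloxy)-5-(4-methoxybenzyloxy)-4-oxo-4H-chromen-3-yl]-5-(benzyloxy)-7-methoxy-2-(4-methoxyphenyl)-4H-chromen-4-one F2. Conjugate addition of 4-methoxyphenylboronic acid to F2 with Pd(OCOCF3)2 and a chiral pyridine–oxazoline ligand in wet 1,2-dichloroethane then places the anisyl group on C2 under catalyst control. Protonation of the resulting enolate from the face away from the new aryl group should give the cis compound, and the route is rejoined at 17. The weak point of this path is that the protonation is only kinetically cis.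

Step 8. Most likely failure: slow reductive elimination from a palladium centre carrying two electron-poor carbon ligands, which leads to loss of iodine from 14 without coupling. Fallback: setting out from 6, LiN(SiMe3)2 and 2,2,2-trifluoroethyl trifluoroacetate give 1-[4-(benzyloxy)-2,6-bis(4-methoxybenzyloxy)phenyl]-4,4,4-trifluorobutane-1,3-dione F3. Treated without isolation with methanesulfonyl azide and Et3N, F3 gives 1-[4-(benzyloxy)-2,6-bis(4-methoxybenzyloxy)phenyl]-2-diazoethanone F4. Coupling of the diazo C–H bond of F4 with 14 under Pd(PPh3)4, Ag2CO3 and Et3N in toluene at room temperature keeps the diazo group and gives 16 directly, so the route is rejoined at 16 and step 9 is not needed.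

Step 12. Most likely failure: hydrogenolytic opening of ring C at O1–C2 or O1''–C2'', which are 4-methoxybenzylic aryl ethers of the same kind as the protecting groups, or epimerisation at C3 and C3'' on a basic catalyst support. Fallback: setting out from 18, BCl3 with pentamethylbenzene as cation scavenger in CH2Cl2 at −78 °C cleaves the aryl benzyl and 4-methoxybenzyl ethers without hydrogen and gives 19 directly. No new compound arises.

Step 1. Most likely failure: overrun to a diether or benzylation at ring carbon, because the phenoxide of the mono-ether competes with that of the triphenol for the halide. Fallback: setting out from 1, Mitsunobu etherification with benzyl alcohol (1.0 equiv), PPh3 and diisopropyl azodicarboxylate in THF at 0 °C engages the most acidic, non-chelated para hydroxyl without a free phenoxide in solution and gives 3 directly. No new compound arises.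

## Further compounds

F0 | step 11 | none | none
F1 | step 10 | 5-(benzyloxy)-3-{2-[4-(benzyloxy)-2-hydroxy-6-(4-methoxybenzyloxy)phenyl]-2-oxoethyl}-7-methoxy-2-(4-methoxyphenyl)-4H-chromen-4-one | COc1ccc(COc2cc(OCc3ccccc3)cc(O)c2C(=O)CC2=C(c3ccc(OC)cc3)Oc3cc(OC)cc(OCc4ccccc4)c3C2=O)cc1
F2 | step 10 | 3-[7-(benzyloxy)-5-(4-methoxybenzyloxy)-4-oxo-4H-chromen-3-yl]-5-(benzyloxy)-7-methoxy-2-(4-methoxyphenyl)-4H-chromen-4-one | O=C1C(=COc2cc(OCc3ccccc3)cc(OCc3ccc(OC)cc3)c12)C1=C(c2ccc(OC)cc2)Oc2cc(OC)cc(OCc3ccccc3)c2C1=O
F3 | step 8 | 1-[4-(benzyloxy)-2,6-bis(4-methoxybenzyloxy)phenyl]-4,4,4-trifluorobutane-1,3-dione | FC(F)(F)C(=O)CC(=O)c1c(OCc2ccc(OC)cc2)cc(OCc2ccccc2)cc1OCc1ccc(OC)cc1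
F4 | step 8 | 1-[4-(benzyloxy)-2,6-bis(4-methoxybenzyloxy)phenyl]-2-diazoethanone | [N-]=[N+]=CC(=O)c1c(OCc2ccc(OC)cc2)cc(OCc2ccccc2)cc1OCc1ccc(OC)cc1
F0 | step 12 | none | none
F0 | step 1 | none | none
A1 | alternative 1 | all-trans 3,4-bis(4-methoxyphenyl)cyclobutane-1,2-dicarboxylic acid | OC(=O)[C@@H]1[C@@H](C(O)=O)[C@H](c2ccc(OC)cc2)[C@H]1c1ccc(OC)cc1
A2 | alternative 1 | exo,exo-2,6-bis(4-methoxyphenyl)-3,7-dioxabicyclo[3.3.0]octane-4,8-dione | O=C1O[C@@H](c3ccc(OC)cc3)[C@H]2[C@@H]1[C@H](c1ccc(OC)cc1)OC2=O
A3 | alternative 2 | (1Z,3Z)-1,4-bis(4-methoxyphenyl)buta-1,3-diene | COc1ccc(/C=C\C=C/c2ccc(OC)cc2)cc1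
A4 | alternative 2 | 2,4-bis(benzyloxy)-6-hydroxybenzaldehyde | O=Cc1c(O)cc(OCc2ccccc2)cc1OCc1ccccc1
A5 | alternative 2 | 2-(benzyloxy)-6-hydroxy-4-methoxybenzaldehyde | O=Cc1c(O)cc(OC)cc1OCc1ccccc1
A6 | alternative 2 | 4,4''-dimethoxy-3,3''-biflavan with 5,7,5''-tribenzyloxy, 7''-methoxy and 4-methoxyphenyl groups | COc1ccc([C@@H]2Oc3cc(OCc4ccccc4)cc(OCc4ccccc4)c3[C@@H](OC)[C@@H]2[C@H]2[C@H](OC)c3c(OCc4ccccc4)cc(OC)cc3O[C@H]2c2ccc(OC)cc2)cc1
A7 | alternative 3 | 2,3-bis[hydroxy(4-methoxyphenyl)methyl]-N1,N4-dimethoxy-N1,N4-dimethylbutanediamide | CON(C)C(=O)[C@@H]([C@@H](O)c1ccc(OC)cc1)[C@@H](C(=O)N(C)OC)[C@@H](O)c1ccc(OC)cc1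
A8 | alternative 3 | 3,5-bis(benzyloxy)-2-(trimethylsilyl)phenyl trifluoromethanesulfonate | C[Si](C)(C)c1c(OCc2ccccc2)cc(OCc2ccccc2)cc1OS(=O)(=O)C(F)(F)F
A9 | alternative 3 | 5,7,5'',7''-tetra-O-benzyl (2R,3R,2''R,3''R)-4',4'''-dimethoxy-3,3''-biflavanone | COc1ccc([C@@H]2Oc3cc(OCc4ccccc4)cc(OCc4ccccc4)c3C(=O)[C@@H]2[C@H]2C(=O)c3c(OCc4ccccc4)cc(OCc4ccccc4)cc3O[C@H]2c2ccc(OC)cc2)cc1
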